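The numbers in the tables were generated by integration for substances that don't exist; noise was put on by code.

Early in east, D reads 56% after 0.333 min and Q is down to 1% after 0.667 min. From there D falls at each reading.

common to all: Q 0.50 mM
- north: E 0.21 mM; run made earlier
- south: E 0.69 mM; run made earlier
- east: E 2.1 mM; run made earlier
- blue: E 0.250 mM; time 6.0 min
- green: E 1.50 mM; time 6.0 min
- violet: E 2.00 mM; time 6.0 min

| run | time / min | D / % | Q / % |
|---|---|---|---|
| north | 0.333 | 13 | 40 |
| north | 0.667 | 13 | 21 |
| north | 1.33 | 19 | 11 |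
| north | 2.00 | 23 | 8 |
| north | 4.00 | 19 | 4 |
| south | 0.417 | 35 | 22 |
| south | 1.00 | 41 | 7 |
| south | 2.00 | 36 | 0 |
| south | 3.00 | 31 | 0 |
| south | 4.00 | 26 | 0 |
| east | 0.333 | 56 | 7 |
| east | 0.667 | 46 | 1 |
| east | 1.33 | 25 | 0 |
| east | 2.00 | 18 | 0 |
| east | 4.00 | 3 | 2 |

(standard deviation of a reading: 1.5 percentage points)



- D at the end, in percent of the Q charged, for each flask in turn (blue, green, violet)

The loss of D read in east between 0.667 min and 2.00 min, a pseudo-first-order rate, is 0.704 min⁻¹; call this the wearing rate of D, and take it as proportional to the E charged. Scaled so, it starts at 0.503 min⁻¹ in green and 0.670 min⁻¹ in violet. But E is consumed as it adds, and south shows the size of that slowing. Its charge predicts 0.231 min⁻¹, yet its D reads a slower 0.163 min⁻¹, a factor of 0.704.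

This reckoning takes east's first D reading as the height D reaches and wears it down over the 5.67 min that follow. Green then ends at 3.24% unslowed and 7.54% with south's factor. Violet, charged close to east, ends near 1.25%.

The forecast, resting on “D decay in south and east”, gave 20%, 5% and 2% for blue, green and violet. Its green figure lies inside this reckoning's span, and its violet figure stands above it.

The flasks give 22.2%, 5.00% and 1.56%, and the forecast holds within its margin.

    E → J (k = 9.90 × 10⁻⁵ s⁻¹)
    2 Q → Z (k = 68.9 L mol⁻¹ s⁻¹)
    Q + E → D + G (k = 57.7 L mol⁻¹ s⁻¹)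
    E + D → X + G (k = 9.23 L mol⁻¹ s⁻¹)
    E + X → L + G (k = 2.02 L mol⁻¹ s⁻¹)

In green, D falls from 16.7% at 3.00 min to 5.00% at 6.00 min, a wearing rate of 0.402 min⁻¹, slower than the 0.503 min⁻¹ scaled from east. Violet, over the same span, reads 0.598 min⁻¹ against the scaled 0.670 min⁻¹, with E at 50.7% of its charge. One reason for green's low end figure is the reaction of 2 Q to Z: the same green run without that step ends at 13.5% D instead of 5.00%.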